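**Plan**

- Retrosynthetic cuts, in order: (i) C3–C9 of the oxepine; (ii) the C6–alkenyl bond; (iii) O1–C2 and C2–C3 of the pyranone; (iv) the aryl–CO2H bond, the two C11–CH3 bonds and the O–C10 bond of the aryl ether.
- Forward: the glycerate-derived chain is attached to the B-ring phenol, converted into the C11 carbinol, and the ring is carboxylated. Esterification with the A-ring ketone, Baker–Venkataraman rearrangement and cyclodehydration give the pyranone. C6 iodination and Suzuki coupling add the alkene, and the oxepine is closed last.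
- Stereochemistry: C10 (R) is the only stereocentre. It comes from methyl (S)-glycerate by one Mitsunobu inversion, and no later step breaks a bond to it. The E-alkene comes from the boronate.
- Enabling feature (flavone numbering; oxepine CH2 = C9, stereocentre = C10, carbinol carbon = C11): C3 is the one free sp2 carbon of the pyranone ring, and its Mg/Cu derivative is a purely carbon-centred vinyl anion that can only C-alkylate. C9 lies two bonds from the aryl-ether oxygen on C10, so a metal there would expel the phenoxide and C9 must be the electrophile. C3–metal plus C9–OTs closes the seven-membered ring C2–C3–C9–C10–O–C2'–C1'.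
- Protecting groups: MOM on O5, O4' and O11 (removed together at the end) and TBDPS on O9 (removed by fluoride, orthogonal to the acetals).

Key step: step 17

Remark: the A-ring ketone is taken as purchased 1-(2,6-dihydroxy-4-methoxyphenyl)ethan-1-one (the 4-methyl ether of phloroacetophenone); its mirror symmetry makes ester formation and pyranone closure unambiguous.

Abbreviations used in names:
- ArSi = 2-{[(2R)-1-[(tert-butyldiphenylsilyl)oxy]-3-(methoxymethoxy)-3-methylbutan-2-yl]oxy}-4-(methoxymethoxy)phenyl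
- ArOH = the same group with 1-hydroxy in place of the silyloxy group
- ArOTs = the same group with 1-(4-methylbenzenesulfonyloxy)

**Route**

Step 1
Reactants: 1 4-bromobenzene-1,3-diol
Product: 2 2-bromo-5-(methoxymethoxy)phenol
Conditions: MOMCl (1.0 equiv), i-Pr2NEt, CH2Cl2, 0 °C
Reagents that add atoms: chloromethyl methyl ether, COCCl
Why: Williamson-type MOM ether formation with one equivalent of reagent should favour the hydroxyl para to bromine, because the ortho-bromo hydroxyl is hindered and engaged in an O–H···Br contact; the minor regioisomer and the bis-ether would be removed by chromatography.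

Step 2
Reactants: 3 methyl (4S)-2,2-dimethyl-1,3-dioxolane-4-carboxylate
Product: 4 methyl (2S)-2,3-dihydroxypropanoate
Conditions: Dowex 50W (H+), MeOH, rt
Reagents that add atoms: none
Why: Acid-catalysed transacetalisation (acetonide methanolysis) should free the diol without touching the methyl ester or the stereocentre.

Step 3
Reactants: 4 methyl (2S)-2,3-dihydroxypropanoate
Product: 5 methyl (2S)-3-[(tert-butyldiphenylsilyl)oxy]-2-hydroxypropanoate
Conditions: TBDPSCl, imidazole, CH2Cl2, 0 °C
Reagents that add atoms: tert-butyl(chloro)diphenylsilane, CC(C)(C)[Si](Cl)(c1ccccc1)c1ccccc1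
Why: Silylation with a bulky chlorosilane is selective for the primary hydroxyl over the hydrogen-bonded secondary α-hydroxy ester hydroxyl.

Step 4
Reactants: 2 2-bromo-5-(methoxymethoxy)phenol; 5 methyl (2S)-3-[(tert-butyldiphenylsilyl)oxy]-2-hydroxypropanoate
Product: 6 methyl (2R)-2-[2-bromo-5-(methoxymethoxy)phenoxy]-3-[(tert-butyldiphenylsilyl)oxy]propanoate
Conditions: PPh3, DIAD, toluene, 0 °C → rt
Reagents that add atoms: none
Why: Mitsunobu etherification, in which the acidic ortho-bromophenol displaces the activated α-hydroxy ester oxygen by SN2 with inversion, so that (S)-C2 of 5 becomes the (R)-aryl ether carbon that ends up as C10.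

Step 5
Reactants: 6 methyl (2R)-2-[2-bromo-5-(methoxymethoxy)phenoxy]-3-[(tert-butyldiphenylsilyl)oxy]propanoate
Product: 8 (3R)-3-[2-bromo-5-(methoxymethoxy)phenoxy]-4-[(tert-butyldiphenylsilyl)oxy]-2-methylbutan-2-ol, via methyl ketone 7 (not isolated)
Conditions: MeMgBr (3 equiv), THF, −40 → 0 °C; aq. NH4Cl
Reagents that add atoms: methylmagnesium bromide, C[Mg]Br
Why: Double Grignard addition to the ester should give the C11 dimethyl carbinol, the aryl bromide and the ethers being inert to MeMgBr at or below 0 °C and carbonyl addition outrunning enolisation of the stereocentre.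

Step 6
Reactants: 8 (3R)-3-[2-bromo-5-(methoxymethoxy)phenoxy]-4-[(tert-butyldiphenylsilyl)oxy]-2-methylbutan-2-ol
Product: 9 {[(2R)-2-[2-bromo-5-(methoxymethoxy)phenoxy]-3-(methoxymethoxy)-3-methylbutyl]oxy}(tert-butyl)diphenylsilane (ArSi–Br)
Conditions: MOMCl, i-Pr2NEt, Bu4NI (cat.), ClCH2CH2Cl, 60 °C
Reagents that add atoms: chloromethyl methyl ether, COCCl
Why: Iodide-catalysed MOM protection of the tertiary alcohol masks O11 as an acetal that tolerates organolithiums, amide bases and fluoride, which keeps the later removal of the TBDPS group unambiguous.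

Step 7
Reactants: 9 ArSi–Br
Product: 11 2-{[(2R)-1-[(tert-butyldiphenylsilyl)oxy]-3-(methoxymethoxy)-3-methylbutan-2-yl]oxy}-4-(methoxymethoxy)benzoic acid (ArSi–CO2H), via aryllithium 10 (not isolated)
Conditions: n-BuLi, THF, −78 °C; CO2; cold dil. HCl to pH 4
Reagents that add atoms: carbon dioxide, O=C=O
Why: Bromine–lithium exchange at −78 °C is far faster than ortho-lithiation or attack on the ethers, and carboxylation of the aryllithium gives the benzoic acid (halogen–metal exchange/carboxylation).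

Step 8
Reactants: 11 ArSi–CO2H; 12 1-(2,6-dihydroxy-4-methoxyphenyl)ethan-1-one
Product: 13 2-acetyl-3-hydroxy-5-methoxyphenyl ArSi-carboxylate
Conditions: EDC·HCl, DMAP (cat.), CH2Cl2, 0 °C → rt (12 in slight excess)
Reagents that add atoms: none
Why: Steglich esterification, in which the two hydroxyls of 12 are equivalent and the one left after the first acylation is chelated to the acetyl group and reacts much more slowly, so the mono-ester should dominate.

Step 9
Reactants: 13 2-acetyl-3-hydroxy-5-methoxyphenyl ArSi-carboxylate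
Product: 14 1-(2,6-dihydroxy-4-methoxyphenyl)-3-ArSi-propane-1,3-dione
Conditions: LiHMDS (3.5 equiv), THF, −78 → 0 °C; AcOH
Reagents that add atoms: none
Why: Baker–Venkataraman rearrangement, in which the ketone enolate attacks the neighbouring aryl ester through a six-membered transition state and the aroyl group moves from oxygen to carbon, forming the future C2–C3 bond.

Step 10
Reactants: 14 1-(2,6-dihydroxy-4-methoxyphenyl)-3-ArSi-propane-1,3-dione
Product: 15 5-hydroxy-7-methoxy-2-ArSi-4H-chromen-4-one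
Conditions: PPTS (cat.), 4 Å MS, ClCH2CH2Cl, 70 °C
Reagents that add atoms: none
Why: Acid-catalysed cyclodehydration of the 1,3-diketone through its hemiketal closes the pyranone, only one flavone being possible because the two A-ring phenols are equivalent, and a pyridinium acid in an aprotic solvent over sieves should spare the MOM acetals and the silyl ether.

Step 11
Reactants: 15 5-hydroxy-7-methoxy-2-ArSi-4H-chromen-4-one
Product: 16 5-hydroxy-6-iodo-7-methoxy-2-ArSi-4H-chromen-4-one
Conditions: BnMe3N·ICl2 (1.05 equiv), CaCO3, CH2Cl2–MeOH, rt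
Reagents that add atoms: benzyltrimethylammonium dichloroiodate, C[N+](C)(C)Cc1ccccc1.Cl[I-]Cl
Why: Electrophilic aromatic iodination with a dichloroiodate salt is directed ortho to the free chelated 5-hydroxyl (C6), the known regiochemistry for 5-hydroxy-7-alkoxyflavones, whereas non-phenolic alkoxyarenes such as the B ring need Lewis-acid activation to react with this reagent.

Step 12
Reactants: 16 5-hydroxy-6-iodo-7-methoxy-2-ArSi-4H-chromen-4-one
Product: 17 6-iodo-7-methoxy-5-(methoxymethoxy)-2-ArSi-4H-chromen-4-one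
Conditions: NaH, MOMCl, DMF, 0 °C → rt
Reagents that add atoms: chloromethyl methyl ether, COCCl
Why: Williamson-type O-alkylation of the sodium phenoxide caps the chelated 5-hydroxyl, which would otherwise consume the amide base and the Grignard reagent later.

Step 13
Reactants: 17 6-iodo-7-methoxy-5-(methoxymethoxy)-2-ArSi-4H-chromen-4-one; 18 (E)-4,4,5,5-tetramethyl-2-(3-methylbut-1-en-1-yl)-1,3,2-dioxaborolane
Product: 19 7-methoxy-5-(methoxymethoxy)-6-[(1E)-3-methylbut-1-en-1-yl]-2-ArSi-4H-chromen-4-one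
Conditions: Pd(OAc)2/SPhos (cat.), K3PO4, dioxane–H2O, 80 °C
Reagents that add atoms: none
Why: Suzuki–Miyaura coupling of the aryl iodide with the alkenylboronate proceeds with retention of the E geometry, and a biaryl dialkylphosphine ligand copes with the di-ortho-substituted iodide.

Step 14
Reactants: 19 7-methoxy-5-(methoxymethoxy)-6-[(1E)-3-methylbut-1-en-1-yl]-2-ArSi-4H-chromen-4-one
Product: 21 3-iodo-7-methoxy-5-(methoxymethoxy)-6-[(1E)-3-methylbut-1-en-1-yl]-2-ArSi-4H-chromen-4-one, via 3-lithioflavone 20 (not isolated)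
Conditions: LDA, THF, −78 °C; I2, −78 °C
Reagents that add atoms: iodine, II
Why: Deprotonation of a flavone at C3 with LDA (the only pyranone C–H, next to C4=O) followed by iodinolysis of the vinyllithium is known flavone chemistry, and LDA at −78 °C does not ortho-lithiate alkoxyarenes.

Step 15
Reactants: 21 3-iodo-7-methoxy-5-(methoxymethoxy)-6-[(1E)-3-methylbut-1-en-1-yl]-2-ArSi-4H-chromen-4-one
Product: 22 3-iodo-7-methoxy-5-(methoxymethoxy)-6-[(1E)-3-methylbut-1-en-1-yl]-2-ArOH-4H-chromen-4-one
Conditions: TBAF, AcOH, THF, 0 °C → rt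
Reagents that add atoms: none
Why: Fluoride-mediated desilylation removes the only silyl group, the MOM acetals and the vinyl iodide being inert and the acetic acid buffer keeping the liberated alkoxide from adding to the chromone.

Step 16
Reactants: 22 3-iodo-7-methoxy-5-(methoxymethoxy)-6-[(1E)-3-methylbut-1-en-1-yl]-2-ArOH-4H-chromen-4-one
Product: 23 3-iodo-7-methoxy-5-(methoxymethoxy)-6-[(1E)-3-methylbut-1-en-1-yl]-2-ArOTs-4H-chromen-4-one
Conditions: TsCl, Et3N, DMAP (cat.), CH2Cl2, 0 °C → rt
Reagents that add atoms: 4-methylbenzenesulfonyl chloride, Cc1ccc(S(=O)(=O)Cl)cc1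
Why: DMAP-catalysed sulfonylation of the primary alcohol, the only free hydroxyl, installs the C9 leaving group.

Step 17
Reactants: 23 3-iodo-7-methoxy-5-(methoxymethoxy)-6-[(1E)-3-methylbut-1-en-1-yl]-2-ArOTs-4H-chromen-4-one
Product: 25 5,4',11-tris-O-(methoxymethyl) ether of target 26 [(10R)-oxepinoflavone], via C3 Grignard reagent 24 (not isolated)
Conditions: i-PrMgCl·LiCl (1.1 equiv), THF, −40 °C; Li2CuCl4 (10 mol%), −40 → 0 °C
Reagents that add atoms: none
Why: Iodine–magnesium exchange at the C3 vinyl iodide (an α-iodoenone, exchanged within minutes at −40 °C) should give the Grignard reagent, which after transmetalation to a cuprate attacks the C9 sulfonate by intramolecular SN2-type oxidative addition and reductive elimination to form C3–C9. The closest known reaction type is the Parham cyclialkylation (halogen–metal exchange followed by ring-closing alkylation), run here under Kochi/Schlosser-type copper catalysis as used for Grignard–alkyl tosylate coupling, the exchange itself being known for 3-iodochromones. The oxepine (C2, C3, C9, C10, O, C2', C1') closes in a 7-exo-tet mode. No stereocentre is formed and no bond to C10 is broken, so the (R) configuration is carried through unchanged. The step needs exchange at C3–I in the presence of the C4 carbonyl, three acetals, the alkene and the sulfonate, which the electron-poor iodide and the low temperature secure, and it needs C- rather than O-alkylation, which follows because the C3 anion has no enolate oxygen. Placing the leaving group on C9 and the metal on C3 avoids β-elimination of the C10 aryloxide, and the tethered primary sulfonate should outrun coupling with the 2-iodopropane formed in the exchange.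

Step 18
Reactants: 25 5,4',11-tris-O-(methoxymethyl) ether of target 26
Product: 26 (10R)-5,4'-dihydroxy-7-methoxy-6-[(1E)-3-methylbut-1-en-1-yl]-3,2'-[C9H2–C10H(C11(CH3)2OH)–O]-bridged flavone (CNP0216454.1)
Conditions: 3 M HCl–MeOH, THF, 25–35 °C
Reagents that add atoms: none
Why: Acid-catalysed acetal methanolysis removes the two aryl MOM ethers and the tertiary alkyl MOM ether in one operation, and brief exposure at or below 35 °C, as practised for MOM removal from prenylated phenols, should leave the styrenyl alkene, the tertiary alcohol and the C10 ether intact.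

**Compound list**

1 | 4-bromobenzene-1,3-diol | Oc1ccc(Br)c(O)c1 | starting material
2 | 2-bromo-5-(methoxymethoxy)phenol | COCOc1ccc(Br)c(O)c1 | intermediate
3 | methyl (4S)-2,2-dimethyl-1,3-dioxolane-4-carboxylate | COC(=O)[C@@H]1COC(C)(C)O1 | starting material
4 | methyl (2S)-2,3-dihydroxypropanoate | O[C@@H](CO)C(=O)OC | intermediate
5 | methyl (2S)-3-[(tert-butyldiphenylsilyl)oxy]-2-hydroxypropanoate | O[C@@H](CO[Si](c1ccccc1)(c1ccccc1)C(C)(C)C)C(=O)OC | intermediate
6 | methyl (2R)-2-[2-bromo-5-(methoxymethoxy)phenoxy]-3-[(tert-butyldiphenylsilyl)oxy]propanoate | Brc1ccc(OCOC)cc1O[C@H](CO[Si](c2ccccc2)(c2ccccc2)C(C)(C)C)C(=O)OC | intermediate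
7 | (3R)-3-[2-bromo-5-(methoxymethoxy)phenoxy]-4-[(tert-butyldiphenylsilyl)oxy]butan-2-one | Brc1ccc(OCOC)cc1O[C@H](CO[Si](c2ccccc2)(c2ccccc2)C(C)(C)C)C(C)=O | intermediate (not isolated)
8 | (3R)-3-[2-bromo-5-(methoxymethoxy)phenoxy]-4-[(tert-butyldiphenylsilyl)oxy]-2-methylbutan-2-ol | Brc1ccc(OCOC)cc1O[C@H](CO[Si](c2ccccc2)(c2ccccc2)C(C)(C)C)C(C)(C)O | intermediate
9 | {[(2R)-2-[2-bromo-5-(methoxymethoxy)phenoxy]-3-(methoxymethoxy)-3-methylbutyl]oxy}(tert-butyl)diphenylsilane (ArSi–Br) | Brc1ccc(OCOC)cc1O[C@H](CO[Si](c2ccccc2)(c2ccccc2)C(C)(C)C)C(C)(C)OCOC | intermediate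
10 | ArSi-lithium (lithium in place of the bromine of 9) | [Li]c1ccc(OCOC)cc1O[C@H](CO[Si](c2ccccc2)(c2ccccc2)C(C)(C)C)C(C)(C)OCOC | intermediate (not isolated)
11 | 2-{[(2R)-1-[(tert-butyldiphenylsilyl)oxy]-3-(methoxymethoxy)-3-methylbutan-2-yl]oxy}-4-(methoxymethoxy)benzoic acid (ArSi–CO2H) | OC(=O)c1ccc(OCOC)cc1O[C@H](CO[Si](c2ccccc2)(c2ccccc2)C(C)(C)C)C(C)(C)OCOC | intermediate
12 | 1-(2,6-dihydroxy-4-methoxyphenyl)ethan-1-one | CC(=O)c1c(O)cc(OC)cc1O | starting material
13 | 2-acetyl-3-hydroxy-5-methoxyphenyl ArSi-carboxylate | CC(=O)c1c(O)cc(OC)cc1OC(=O)c2ccc(OCOC)cc2O[C@H](CO[Si](c3ccccc3)(c3ccccc3)C(C)(C)C)C(C)(C)OCOC | intermediate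
14 | 1-(2,6-dihydroxy-4-methoxyphenyl)-3-ArSi-propane-1,3-dione | COc1cc(O)c(C(=O)CC(=O)c2ccc(OCOC)cc2O[C@H](CO[Si](c3ccccc3)(c3ccccc3)C(C)(C)C)C(C)(C)OCOC)c(O)c1 | intermediate
15 | 5-hydroxy-7-methoxy-2-ArSi-4H-chromen-4-one | COc1cc2oc(-c3ccc(OCOC)cc3O[C@H](CO[Si](c4ccccc4)(c4ccccc4)C(C)(C)C)C(C)(C)OCOC)cc(=O)c2c(O)c1 | intermediate
16 | 5-hydroxy-6-iodo-7-methoxy-2-ArSi-4H-chromen-4-one | COc1cc2oc(-c3ccc(OCOC)cc3O[C@H](CO[Si](c4ccccc4)(c4ccccc4)C(C)(C)C)C(C)(C)OCOC)cc(=O)c2c(O)c1I | intermediate
17 | 6-iodo-7-methoxy-5-(methoxymethoxy)-2-ArSi-4H-chromen-4-one | COc1cc2oc(-c3ccc(OCOC)cc3O[C@H](CO[Si](c4ccccc4)(c4ccccc4)C(C)(C)C)C(C)(C)OCOC)cc(=O)c2c(OCOC)c1I | intermediate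
18 | (E)-4,4,5,5-tetramethyl-2-(3-methylbut-1-en-1-yl)-1,3,2-dioxaborolane | CC(C)/C=C/B1OC(C)(C)C(C)(C)O1 | starting material
19 | 7-methoxy-5-(methoxymethoxy)-6-[(1E)-3-methylbut-1-en-1-yl]-2-ArSi-4H-chromen-4-one | COc1cc2oc(-c3ccc(OCOC)cc3O[C@H](CO[Si](c4ccccc4)(c4ccccc4)C(C)(C)C)C(C)(C)OCOC)cc(=O)c2c(OCOC)c1/C=C/C(C)C | intermediate
20 | 3-lithio derivative of 19 | COc1cc2oc(-c3ccc(OCOC)cc3O[C@H](CO[Si](c4ccccc4)(c4ccccc4)C(C)(C)C)C(C)(C)OCOC)c([Li])c(=O)c2c(OCOC)c1/C=C/C(C)C | intermediate (not isolated)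
21 | 3-iodo-7-methoxy-5-(methoxymethoxy)-6-[(1E)-3-methylbut-1-en-1-yl]-2-ArSi-4H-chromen-4-one | COc1cc2oc(-c3ccc(OCOC)cc3O[C@H](CO[Si](c4ccccc4)(c4ccccc4)C(C)(C)C)C(C)(C)OCOC)c(I)c(=O)c2c(OCOC)c1/C=C/C(C)C | intermediate
22 | 3-iodo-7-methoxy-5-(methoxymethoxy)-6-[(1E)-3-methylbut-1-en-1-yl]-2-ArOH-4H-chromen-4-one | COc1cc2oc(-c3ccc(OCOC)cc3O[C@H](CO)C(C)(C)OCOC)c(I)c(=O)c2c(OCOC)c1/C=C/C(C)C | intermediate
23 | 3-iodo-7-methoxy-5-(methoxymethoxy)-6-[(1E)-3-methylbut-1-en-1-yl]-2-ArOTs-4H-chromen-4-one | COc1cc2oc(-c3ccc(OCOC)cc3O[C@H](COS(=O)(=O)c4ccc(C)cc4)C(C)(C)OCOC)c(I)c(=O)c2c(OCOC)c1/C=C/C(C)C | intermediate (key-step precursor)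
24 | 3-(chloromagnesio) derivative of 23 (MgCl in place of iodine) | COc1cc2oc(-c3ccc(OCOC)cc3O[C@H](COS(=O)(=O)c4ccc(C)cc4)C(C)(C)OCOC)c([Mg]Cl)c(=O)c2c(OCOC)c1/C=C/C(C)C | intermediate (not isolated)
25 | 5,4',11-tris-O-(methoxymethyl) ether of 26: (10R)-oxepinoflavone with C3 joined through C9H2–C10H[C11(CH3)2OCH2OCH3]–O to C2' | COc1cc2oc3c(c(=O)c2c(OCOC)c1/C=C/C(C)C)C[C@H](C(C)(C)OCOC)Oc1cc(OCOC)ccc1-3 | intermediate (key-step product)
26 | (10R)-5,4'-dihydroxy-7-methoxy-6-[(1E)-3-methylbut-1-en-1-yl]-3,2'-[C9H2–C10H(C11(CH3)2OH)–O]-bridged flavone (CNP0216454.1) | COc1cc2oc3c(c(=O)c2c(O)c1/C=C/C(C)C)C[C@H](C(C)(C)O)Oc1cc(O)ccc1-3 | target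

**Step count and risks**

Total steps: 18. Longest linear sequence: 17 (steps 2–18, from 3).

Most likely to fail: steps 17, 11 and 14.

Step 17. The displacement at C9 may be too slow, because the sulfonate is β-branched and β-oxygenated. Meanwhile the C3 organometallic can be protonated, can open the pyranone by expelling the ring phenoxide, or can be alkylated by 2-iodopropane. The fallback leaves the route at alcohol 22 and rejoins it at 25, keeping C3 as nucleophile and C9 as electrophile but using a carbonyl as the electrophile. Dess–Martin oxidation (NaHCO3, CH2Cl2) would give the C9 aldehyde F1; its descriptor is 2S only because CHO outranks C11, and the spatial arrangement is that of 22. Intramolecular Nozaki–Hiyama–Kishi coupling of the C3 iodide with the aldehyde (CrCl2, cat. NiCl2, DMF, rt) should close the oxepine as the C9 carbinol F2, either C9 epimer being usable. Acylation with 1,1'-thiocarbonyldiimidazole (DMAP, CH2Cl2) would give the C9 imidazole-1-carbothioate F3, and Barton–McCombie deoxygenation (Bu3SnH, AIBN, toluene, 90 °C) would remove the C9 oxygen to reach 25.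

Step 11. Regiocontrol may be lost: iodination could occur at C8 or at the 3',5'-positions of the dialkoxyphenyl ring, or proceed twice. The fallback places the iodine before the rings are joined; it sets out from ketone 12 (with acid 11) and returns at 17. The symmetric ketone can give only one mono-iodide, the mono-iodo ketone F4 (BnMe3N·ICl2, CaCO3). Steglich esterification with 11 at the hydroxyl remote from iodine would give the mono-ester F5, and the iodine-flanked hydroxyl would then be capped (MOMCl, i-Pr2NEt) as the MOM ether F6. Baker–Venkataraman rearrangement (LiHMDS) would lead to the diketone F7, whose single free phenol can close the pyranone (PPTS, sieves) only so as to put iodine at C6, giving 17.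

Step 14. Deprotonation may be incomplete or unselective, the 3-lithio species may open to the alkynone phenoxide before iodine is added, or the amide may add to the chromone. The fallback dispenses with the C3 iodide; it sets out from 19 and returns at 25. Desilylation (TBAF, AcOH) would give the primary alcohol F8 and sulfonylation (TsCl, Et3N, DMAP) the tosylate F9. C3–H would then be magnesiated directly with TMPMgCl·LiCl (THF, −20 °C), a hindered amide base of the type known to metalate chromones and to spare sulfonate esters, and Li2CuCl4 would trigger the same C3–C9 closure to 25.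

**Further compounds**

F1 | step 17 | (2S)-2-(2-{3-iodo-7-methoxy-5-(methoxymethoxy)-6-[(1E)-3-methylbut-1-en-1-yl]-4-oxo-4H-chromen-2-yl}-5-(methoxymethoxy)phenoxy)-3-(methoxymethoxy)-3-methylbutanal | COc1cc2oc(-c3ccc(OCOC)cc3O[C@H](C=O)C(C)(C)OCOC)c(I)c(=O)c2c(OCOC)c1/C=C/C(C)C
F2 | step 17 | 9-hydroxy derivative of 25 (C9 epimers, 10R) | COc1cc2oc3c(c(=O)c2c(OCOC)c1/C=C/C(C)C)C(O)[C@H](C(C)(C)OCOC)Oc1cc(OCOC)ccc1-3
F3 | step 17 | O-(C9) 1H-imidazole-1-carbothioate of F2 | COc1cc2oc3c(c(=O)c2c(OCOC)c1/C=C/C(C)C)C(OC(=S)n1ccnc1)[C@H](C(C)(C)OCOC)Oc1cc(OCOC)ccc1-3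
F4 | step 11 | 1-(2,6-dihydroxy-3-iodo-4-methoxyphenyl)ethan-1-one | CC(=O)c1c(O)cc(OC)c(I)c1O
F5 | step 11 | 2-acetyl-3-hydroxy-4-iodo-5-methoxyphenyl ArSi-carboxylate | CC(=O)c1c(O)c(I)c(OC)cc1OC(=O)c2ccc(OCOC)cc2O[C@H](CO[Si](c3ccccc3)(c3ccccc3)C(C)(C)C)C(C)(C)OCOC
F6 | step 11 | 2-acetyl-4-iodo-5-methoxy-3-(methoxymethoxy)phenyl ArSi-carboxylate | CC(=O)c1c(OCOC)c(I)c(OC)cc1OC(=O)c2ccc(OCOC)cc2O[C@H](CO[Si](c3ccccc3)(c3ccccc3)C(C)(C)C)C(C)(C)OCOC
F7 | step 11 | 1-[6-hydroxy-3-iodo-4-methoxy-2-(methoxymethoxy)phenyl]-3-ArSi-propane-1,3-dione | COCOc1c(I)c(OC)cc(O)c1C(=O)CC(=O)c2ccc(OCOC)cc2O[C@H](CO[Si](c3ccccc3)(c3ccccc3)C(C)(C)C)C(C)(C)OCOC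
F8 | step 14 | 7-methoxy-5-(methoxymethoxy)-6-[(1E)-3-methylbut-1-en-1-yl]-2-ArOH-4H-chromen-4-one | COc1cc2oc(-c3ccc(OCOC)cc3O[C@H](CO)C(C)(C)OCOC)cc(=O)c2c(OCOC)c1/C=C/C(C)C
F9 | step 14 | 7-methoxy-5-(methoxymethoxy)-6-[(1E)-3-methylbut-1-en-1-yl]-2-ArOTs-4H-chromen-4-one | COc1cc2oc(-c3ccc(OCOC)cc3O[C@H](COS(=O)(=O)c4ccc(C)cc4)C(C)(C)OCOC)cc(=O)c2c(OCOC)c1/C=C/C(C)C
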